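The eta run stopped short of its charge and stayed there, and the gamma run did the same. The question is what that plateau means for a new flask.

| setting | eta | gamma | flask |
|---|---|---|---|
| free monomer | 0.034 M | 0.075 M | 0.050 M |
| initiator | 0.10 mM | 0.10 mM | 0.10 mM |
| impurity | 19 µM | 19 µM | 19 µM |
| remark | run made earlier | run made earlier |  |
| time |  |  | 2.0 h |

| run | time / min | monomer in chains / % | free monomer / % |
|---|---|---|---|
| eta | 8.00 | 66.1 | 32.5 |
| eta | 15.0 | 85.2 | 15.4 |
| eta | 25.0 | 85.9 | 11.4 |
| eta | 50.0 | 86.6 | 13.7 |
| eta | 90.0 | 87.3 | 11.4 |
| gamma | 8.00 | 82.7 | 18.4 |
| gamma | 25.0 | 94.9 | 4.3 |
| gamma | 40.0 | 95.2 | 4.7 |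
| gamma | 60.0 | 95.5 | 6.1 |
| gamma | 90.0 | 96.4 | 5.7 |

(standard deviation of a reading: 1 percentage point)

- the average divides the monomer in chains by the number of chains begun, living and dead together
- steps that have been proposed: free monomer + living end -> monomer in chains + living end; initiator + impurity -> spent initiator A; free monomer + initiator -> living end + monomer in chains; initiator + monomer in chains -> spent initiator B; monomer in chains + living end -> free monomer + living end
- the earlier runs do not show the number of chains; that part of a forecast is a guess

- average number of monomer units in a chain (chains begun, living or dead) at 2.0 h
- part of the free monomer that has reacted at 2.0 h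

From 25.0 min on, free monomer in eta averages 12.2 % of charge, and in gamma 5.20 %. A fixed percentage left is therefore out. Eta's percentage is 2.35 times gamma's, while gamma's charge is 2.21 times eta's, which points to a fixed concentration: 4.14 mM against 3.90 mM. Their mean is the ceiling concentration M*, the free monomer left standing when addition to living ends and return from chains balance (the equilibrium monomer concentration): 4.02 mM. The flask should then keep 8.04 % of its charge, so the part of the free monomer reacted, c, is 92.0 %.

But is the flask there by the asked time? Eta's excess over its plateau falls from 20 percentage points to 3.2 points between 8.00 min and 15.0 min, a reading of 2.64 min per half-life. That second excess rests on readings with a scatter of 1 point, so the reading is rough. Still, 2.0 h holds 45.5 such half-lives, and eta carries the flask's charges of initiator and impurity.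

The chains are weaker ground, since the runs do not show their number. If impurity destroys its equal of initiator, the average number of monomer units in a chain, dp, is 568; if the whole initiator charge begins chains, dp is 460. The first is the guess kept here.

The forecast gives dp 580 and c 92.4 %: “Both are consistent with one equilibrium free monomer level of about 0.0038 M, independent of charge.”

The flask gives dp 602 and c 91.6 %.

    free monomer + living end → monomer in chains + living end, rate k1*[living end]*[free monomer] (k = 68.8 L mol⁻¹ s⁻¹)
    initiator + impurity → spent initiator A (k = 925 L mol⁻¹ s⁻¹)
    free monomer + initiator → living end + monomer in chains (k = 0.138 L mol⁻¹ s⁻¹)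
    initiator + monomer in chains → spent initiator B (k = 0.00893 L mol⁻¹ s⁻¹)
    monomer in chains + living end → free monomer + living end, rate k5*[living end] as long as [monomer in chains] is above zero (k = 0.288 s⁻¹)

At 2.00 h the step from free monomer to monomer in chains has a half-life of 2.2 min, far shorter than the 2.0 h of the flask. The ratio of making to loss of monomer in chains, each step taken net, then stands at 1.00. Free monomer in the flask reads 8.37 % at 1.00 h and 8.37 % at 2.00 h, against 8.04 % from M*. For the neighbour flask charged with 0.085 M of free monomer, M* gives 4.73 % left, and that flask holds 4.92 %.

The runs are simulated on assumed constants; scatter was added.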